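## Retrosynthetic overview

1. The target is a 3-benzylchromone whose ring A (C4a, C5, C6, C7, C8, C8a) is fully substituted: the C4 carbonyl on C4a, OMe on C5, Me on C6, free OH on C7, CHO on C8 and the ring oxygen O1 on C8a. The plan rests on making this ring with its three oxygens already told apart.
2. Ring C is cut last at O1–C2 and C2–C3 (C2 from DMF). C4–C4a is then cut to an aryllithium at C4a, the one ring C–H, flanked by the C5 and C8a oxygens, and the Weinreb amide of 3-(4-methoxyphenyl)propanoic acid, which brings ring B.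
3. Ring A is cut at C7–C8, C4a–C8a and C6–C7: Danheiser benzannulation of 3-methoxy-4-methylcyclobutenone (C4a, C5, C6, C7) with the siloxyalkyne i-Pr3SiO–C≡C–CH(OEt)2 (C8a, C8 and the masked aldehyde).
4. The cyclobutenone comes from methoxyethyne and methylketene; the siloxyalkyne comes from ethyl diethoxyacetate by ester homologation to the ynolate.
5. Order of ring formation: ring A (step 4), then ring C (step 10); ring B is bought.

Key step: step 4

Remark: chromone numbering (O1, C2, C3, C4, C4a, C5–C8, C8a) is used for ring atoms throughout. The target has no stereocentre; compounds 6, 12, 14 and 24 are racemic and their stereocentres are destroyed later.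

## Route

Step 1
Reactants: 1 chloroacetaldehyde dimethyl acetal (2-chloro-1,1-dimethoxyethane)
Product: 3 methoxyethyne, via sodium methoxyethynide 2 (not isolated)
Conditions: NaNH2 (3 equiv), liq. NH3, −33 °C; then cold satd aq. NaCl; distil
Reagents that add atoms: none
Why: Double β-elimination with excess amide base (loss of methanol, then of HCl) leads to the sodium acetylide 2, which the aqueous quench protonates, and the low-boiling ynol ether is distilled out of the flask.

Step 2
Reactants: 3 methoxyethyne; 4 propanoyl chloride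
Product: 6 3-methoxy-4-methylcyclobut-2-en-1-one (racemic), via methylketene 5 (not isolated)
Conditions: Et3N, Et2O, 0 °C → rt (4 added slowly to 3 in excess)
Reagents that add atoms: none
Why: Ketene–alkyne (2+2) cycloaddition: Et3N dehydrochlorinates 4 to methylketene 5, whose carbonyl carbon is attacked by the unsubstituted, nucleophilic carbon of the ynol ether before ring closure, giving the 3-alkoxycyclobutenone with a racemic C4 stereocentre that is erased in step 4.

Step 3
Reactants: 7 ethyl 2,2-diethoxyacetate
Product: 10 [(3,3-diethoxyprop-1-yn-1-yl)oxy]triisopropylsilane, via lithium dibromoenolate 8 (not isolated), via lithium ynolate 9 (not isolated)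
Conditions: CH2Br2, lithium 2,2,6,6-tetramethylpiperidide, THF, −78 °C; 7; LiN(SiMe3)2; s-BuLi, −78 °C → rt; i-Pr3SiCl, 0 °C → rt (Et3N-washed silica)
Reagents that add atoms: dibromomethane BrCBr; chlorotriisopropylsilane CC(C)[Si](Cl)(C(C)C)C(C)C
Why: Kowalski ester homologation to an ynolate: LiCHBr2 adds to the ester, the dibromo enolate 8 undergoes bromine–lithium exchange and 1,2-shift of the diethoxymethyl group to give ynolate 9, and the bulky silyl chloride traps it on oxygen; expulsion of ethoxide from 9 would require an alkoxypropadienone and is not expected.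

Step 4
Reactants: 6 3-methoxy-4-methylcyclobut-2-en-1-one; 10 [(3,3-diethoxyprop-1-yn-1-yl)oxy]triisopropylsilane
Product: 15 2-(diethoxymethyl)-5-methoxy-6-methyl-3-(triisopropylsilyloxy)phenol, via vinylketene 11 (not isolated), via vinylcyclobutenone 12 (not isolated), via dienylketene 13 (not isolated), via cyclohexadienone 14 (not isolated)
Conditions: toluene, 80 °C then 110 °C, sealed tube, argon, base-washed glassware (10, 1.3 equiv)
Reagents that add atoms: none
Why: On heating, 6 opens in a four-electron electrocyclic process to vinylketene 11, whose carbonyl carbon (future C7) is attacked by the acetal-bearing, nucleophilic carbon of 10 (future C8) while its α-carbon (future C4a) bonds to the silyloxy carbon (future C8a), a ketene–alkyne (2+2) cycloaddition that gives 12. A second four-electron opening turns 12 into dienylketene 13, and ring A closes by thermal disrotatory six-electron electrocyclization between C7 and C6 to dienone 14, which tautomerizes to phenol 15. This is the Danheiser benzannulation of a 3-alkoxycyclobutenone with a trialkylsilyloxyalkyne. No stereocentre is left, since those of 6, 12 and 14 vanish on ring opening and aromatization. The step needs the regiochemistry of the (2+2) addition, which the polarization of the siloxyalkyne secures (the carbon remote from oxygen is the nucleophile), and capture of 11 ahead of its dimerization, which the excess of 10 supports. The medium is neutral and aprotic, so the acetal and the aryl silyl ether should persist, and C4a is left as the only unsubstituted ring carbon.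

Step 5
Reactants: 15 2-(diethoxymethyl)-5-methoxy-6-methyl-3-(triisopropylsilyloxy)phenol
Product: 17 [2-(diethoxymethyl)-5-methoxy-3-(methoxymethoxy)-4-methylphenoxy]triisopropylsilane, via sodium phenolate 16 (not isolated)
Conditions: NaH, THF–DMF, 0 °C; then MOMCl, 0 °C → rt
Reagents that add atoms: chloromethyl methyl ether COCCl
Why: Williamson etherification of the sodium phenolate, which removes the acidic C7 hydroxyl next to the acetal before the silyl ether is cleaved.

Step 6
Reactants: 17 [2-(diethoxymethyl)-5-methoxy-3-(methoxymethoxy)-4-methylphenoxy]triisopropylsilane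
Product: 19 2-(diethoxymethyl)-5-methoxy-1,3-bis(methoxymethoxy)-4-methylbenzene, via ammonium phenolate 18 (not isolated)
Conditions: Bu4NF, THF, 0 °C; then i-Pr2NEt, MOMCl, 0 °C → rt
Reagents that add atoms: chloromethyl methyl ether COCCl
Why: Fluoride cleaves the aryl silyl ether and the ammonium phenolate 18 is alkylated in the same flask (desilylative Williamson etherification), exchanging a silyl ether that shields C4a for a methoxymethyl ether that directs lithiation to it.

Step 7
Reactants: 20 3-(4-methoxyphenyl)propanoic acid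
Product: 22 N-methoxy-3-(4-methoxyphenyl)-N-methylpropanamide, via acyl imidazole 21 (not isolated)
Conditions: CDI, CH2Cl2, rt; then MeNHOMe·HCl, rt
Reagents that add atoms: N,O-dimethylhydroxylamine hydrochloride CNOC.Cl
Why: Weinreb amide formation through the acyl imidazole 21.

Step 8
Reactants: 19 2-(diethoxymethyl)-5-methoxy-1,3-bis(methoxymethoxy)-4-methylbenzene; 22 N-methoxy-3-(4-methoxyphenyl)-N-methylpropanamide
Product: 25 1-[3-(diethoxymethyl)-6-methoxy-2,4-bis(methoxymethoxy)-5-methylphenyl]-3-(4-methoxyphenyl)propan-1-one, via aryllithium 23 (not isolated), via lithium hemiaminal alkoxide 24 (not isolated)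
Conditions: n-BuLi, THF, 0 °C; then 22, −78 °C → 0 °C; aq. NH4Cl
Reagents that add atoms: none
Why: Directed ortho-metalation followed by Weinreb ketone synthesis: the only ring hydrogen, at C4a, lies between the C8a methoxymethoxy and C5 methoxy groups and is removed by n-BuLi, and the aryllithium 23 adds once to 22 because the chelated adduct 24 does not collapse before the quench.

Step 9
Reactants: 25 1-[3-(diethoxymethyl)-6-methoxy-2,4-bis(methoxymethoxy)-5-methylphenyl]-3-(4-methoxyphenyl)propan-1-one
Product: 26 2,6-dihydroxy-4-methoxy-3-[3-(4-methoxyphenyl)propanoyl]-5-methylbenzaldehyde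
Conditions: 3 M aq. HCl, THF–MeOH, 50 °C
Reagents that add atoms: water O
Why: Acid-catalysed hydrolysis of both methoxymethyl ethers and of the diethyl acetal in one operation, giving a product held by hydrogen bonds from its two hydroxyls to the ketone and aldehyde carbonyls.

Step 10
Reactants: 26 2,6-dihydroxy-4-methoxy-3-[3-(4-methoxyphenyl)propanoyl]-5-methylbenzaldehyde
Product: 28 7-hydroxy-5-methoxy-3-[(4-methoxyphenyl)methyl]-6-methyl-4-oxo-4H-chromene-8-carbaldehyde, via enaminone 27 (not isolated)
Conditions: BF3·OEt2, DMF, 50 °C; then MsCl, 80 °C; aq. NaOAc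
Reagents that add atoms: N,N-dimethylformamide CN(C)C=O
Why: Vilsmeier-type aminomethylenation of the α-methylene of the BF3-chelated ortho-hydroxyaryl ketone (the BF3·OEt2–DMF–MsCl one-carbon chromone synthesis used for isoflavones and 3-benzylchromones) gives enaminone 27, held in the flask as its boron chelate, and conjugate addition of the C8a hydroxyl with loss of dimethylamine closes ring C by 6-endo-trig cyclization; only the C8a hydroxyl is ortho to the ketone and ring A has no free position to formylate.

## Compound list

1 | chloroacetaldehyde dimethyl acetal (2-chloro-1,1-dimethoxyethane) | COC(CCl)OC | starting material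
2 | sodium methoxyethynide (not isolated) | [Na+].[C-]#COC | intermediate
3 | methoxyethyne | COC#C | intermediate
4 | propanoyl chloride | CCC(=O)Cl | starting material
5 | methylketene, prop-1-en-1-one (not isolated) | CC=C=O | intermediate
6 | 3-methoxy-4-methylcyclobut-2-en-1-one (racemic) | COC1=CC(=O)C1C | intermediate
7 | ethyl 2,2-diethoxyacetate | CCOC(=O)C(OCC)OCC | starting material
8 | lithium 1,1-dibromo-3,3-diethoxyprop-1-en-2-olate (not isolated) | [Li+].[O-]C(=C(Br)Br)C(OCC)OCC | intermediate
9 | lithium 3,3-diethoxyprop-1-yn-1-olate (not isolated) | [Li+].[O-]C#CC(OCC)OCC | intermediate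
10 | [(3,3-diethoxyprop-1-yn-1-yl)oxy]triisopropylsilane | CCOC(OCC)C#CO[Si](C(C)C)(C(C)C)C(C)C | intermediate
11 | (3Z)-3-methoxypenta-1,3-dien-1-one (not isolated) | C/C=C(\OC)C=C=O | intermediate
12 | 2-(diethoxymethyl)-4-[(1Z)-1-methoxyprop-1-en-1-yl]-3-(triisopropylsilyloxy)cyclobut-2-en-1-one (racemic, not isolated) | CCOC(OCC)C1=C(O[Si](C(C)C)(C(C)C)C(C)C)C(C(/OC)=C/C)C1=O | intermediate
13 | (3E,5Z)-2-(diethoxymethyl)-5-methoxy-3-(triisopropylsilyloxy)hepta-1,3,5-trien-1-one (not isolated) | CCOC(OCC)C(=C=O)/C(O[Si](C(C)C)(C(C)C)C(C)C)=C\C(OC)=C\C | intermediate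
14 | 2-(diethoxymethyl)-5-methoxy-6-methyl-3-(triisopropylsilyloxy)cyclohexa-2,4-dien-1-one (racemic, not isolated) | CCOC(OCC)C1=C(O[Si](C(C)C)(C(C)C)C(C)C)C=C(OC)C(C)C1=O | intermediate
15 | 2-(diethoxymethyl)-5-methoxy-6-methyl-3-(triisopropylsilyloxy)phenol | CCOC(OCC)c1c(O)c(C)c(OC)cc1O[Si](C(C)C)(C(C)C)C(C)C | intermediate
16 | sodium 2-(diethoxymethyl)-5-methoxy-6-methyl-3-(triisopropylsilyloxy)phenolate (not isolated) | [Na+].[O-]c1c(C)c(OC)cc(O[Si](C(C)C)(C(C)C)C(C)C)c1C(OCC)OCC | intermediate
17 | [2-(diethoxymethyl)-5-methoxy-3-(methoxymethoxy)-4-methylphenoxy]triisopropylsilane | CCOC(OCC)c1c(OCOC)c(C)c(OC)cc1O[Si](C(C)C)(C(C)C)C(C)C | intermediate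
18 | tetrabutylammonium 2-(diethoxymethyl)-5-methoxy-3-(methoxymethoxy)-4-methylphenolate (not isolated) | CCCC[N+](CCCC)(CCCC)CCCC.[O-]c1cc(OC)c(C)c(OCOC)c1C(OCC)OCC | intermediate
19 | 2-(diethoxymethyl)-5-methoxy-1,3-bis(methoxymethoxy)-4-methylbenzene | CCOC(OCC)c1c(OCOC)cc(OC)c(C)c1OCOC | intermediate
20 | 3-(4-methoxyphenyl)propanoic acid | COc1ccc(CCC(=O)O)cc1 | starting material
21 | 1-(1H-imidazol-1-yl)-3-(4-methoxyphenyl)propan-1-one (not isolated) | COc1ccc(CCC(=O)n2ccnc2)cc1 | intermediate
22 | N-methoxy-3-(4-methoxyphenyl)-N-methylpropanamide | COc1ccc(CCC(=O)N(C)OC)cc1 | intermediate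
23 | [3-(diethoxymethyl)-6-methoxy-2,4-bis(methoxymethoxy)-5-methylphenyl]lithium (not isolated) | [Li]c1c(OC)c(C)c(OCOC)c(C(OCC)OCC)c1OCOC | intermediate
24 | lithium 1-[3-(diethoxymethyl)-6-methoxy-2,4-bis(methoxymethoxy)-5-methylphenyl]-1-[methoxy(methyl)amino]-3-(4-methoxyphenyl)propan-1-olate (racemic, not isolated) | [Li+].[O-]C(CCc1ccc(OC)cc1)(N(C)OC)c1c(OC)c(C)c(OCOC)c(C(OCC)OCC)c1OCOC | intermediate
25 | 1-[3-(diethoxymethyl)-6-methoxy-2,4-bis(methoxymethoxy)-5-methylphenyl]-3-(4-methoxyphenyl)propan-1-one | COc1ccc(CCC(=O)c2c(OC)c(C)c(OCOC)c(C(OCC)OCC)c2OCOC)cc1 | intermediate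
26 | 2,6-dihydroxy-4-methoxy-3-[3-(4-methoxyphenyl)propanoyl]-5-methylbenzaldehyde | COc1ccc(CCC(=O)c2c(O)c(C=O)c(O)c(C)c2OC)cc1 | intermediate
27 | 3-[(2E)-3-(dimethylamino)-2-(4-methoxybenzyl)prop-2-enoyl]-2,6-dihydroxy-4-methoxy-5-methylbenzaldehyde (not isolated; written as the free enaminone) | CN(C)/C=C(\Cc1ccc(OC)cc1)C(=O)c1c(O)c(C=O)c(O)c(C)c1OC | intermediate
28 | 7-hydroxy-5-methoxy-3-[(4-methoxyphenyl)methyl]-6-methyl-4-oxo-4H-chromene-8-carbaldehyde | COc1ccc(Cc2coc3c(C=O)c(O)c(C)c(OC)c3c2=O)cc1 | target

## Step count and risks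

Total step count: 10. Longest linear sequence: 8 (steps 1, 2, 4, 5, 6, 8, 9, 10).

**Step 4 (key step).** The acetal makes the alkyne less nucleophilic, so capture of vinylketene 11 may be slow. Ketene dimerization, a 1,5-hydrogen shift from the γ-methyl group of the inward-rotated isomer, and O-acylation of the product phenol by the ketene could then take over. The fallback sets out from cyclobutenone 6 and siloxyalkyne 10 and comes back at bis-ether 19; it cuts ring A differently, with C8a as the ketene carbon. 6 is hydrolysed (1 M aq. HCl, THF) to 3-hydroxy-2-methylcyclobut-2-en-1-one F1, the enol of 2-methylcyclobutane-1,3-dione. O-Methylation with Me3SiCHN2 in MeOH–toluene gives the transposed 3-methoxy-2-methylcyclobut-2-en-1-one F2. Its vinylketene is α-methyl-substituted, so it should dimerize less readily, and it has no γ-alkyl group from which hydrogen can shift. Heating F2 with 10 (toluene, 110 °C) forms C8–C8a, C6–C7 and C4a–C8a and should give 2-(diethoxymethyl)-5-methoxy-4-methyl-3-(triisopropylsilyloxy)phenol F3, with the free hydroxyl on C8a and the silyl ether on C7. Bu4NF (THF, 0 °C, pH 7 work-up) gives 2-(diethoxymethyl)-5-methoxy-4-methylbenzene-1,3-diol F4, and MOMCl with i-Pr2NEt protects both hydroxyls to give 19.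

**Step 3.** The 1,2-shift of the electron-poor diethoxymethyl group in the bromo-lithio enolate may be slow, so the carbenoid may decompose on warming in the presence of excess alkyllithium. The fallback sets out from ester 7 and comes back at ynolate 9, then 10; it makes the ynolate by oxidation instead of rearrangement. 7 is reduced with i-Bu2AlH (CH2Cl2, −78 °C) to 2,2-diethoxyacetaldehyde F5. Ohira–Bestmann homologation (dimethyl (1-diazo-2-oxopropyl)phosphonate, K2CO3, MeOH) gives 3,3-diethoxyprop-1-yne F6, a compound that can also be bought. n-BuLi gives lithium 3,3-diethoxyprop-1-yn-1-ide F7. Oxidation of F7 with LiOOt-Bu (from t-BuOOH and LiN(SiMe3)2, THF, −78 to 0 °C) gives ynolate 9 at low temperature, and i-Pr3SiOTf at −78 °C gives 10.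

**Step 10.** BF3 may be tied up by the C8 aldehyde and the two hydroxyls, slowing enolization of the ketone, and the chloroiminium reagent may attack the free C7 hydroxyl, so ring closure may stay incomplete. The fallback sets out from ketone 25 and comes back at target 28; it forms the C2 carbon before any phenol or the aldehyde is free. 25 is heated with t-BuOCH(NMe2)2 (toluene, 110 °C) to give (2E)-1-[3-(diethoxymethyl)-6-methoxy-2,4-bis(methoxymethoxy)-5-methylphenyl]-3-(dimethylamino)-2-[(4-methoxyphenyl)methyl]prop-2-en-1-one F8. 3 M aq. HCl in THF–MeOH at 50 °C then removes both methoxymethyl ethers and the acetal, and the freed C8a hydroxyl adds to the enaminone with loss of dimethylamine to give 28.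

Further compounds
F1 | step 4 | 3-hydroxy-2-methylcyclobut-2-en-1-one (enol of 2-methylcyclobutane-1,3-dione) | CC1=C(O)CC1=O
F2 | step 4 | 3-methoxy-2-methylcyclobut-2-en-1-one | COC1=C(C)C(=O)C1
F3 | step 4 | 2-(diethoxymethyl)-5-methoxy-4-methyl-3-(triisopropylsilyloxy)phenol | CCOC(OCC)c1c(O)cc(OC)c(C)c1O[Si](C(C)C)(C(C)C)C(C)C
F4 | step 4 | 2-(diethoxymethyl)-5-methoxy-4-methylbenzene-1,3-diol | CCOC(OCC)c1c(O)cc(OC)c(C)c1O
F5 | step 3 | 2,2-diethoxyacetaldehyde | CCOC(C=O)OCC
F6 | step 3 | 3,3-diethoxyprop-1-yne | CCOC(OCC)C#C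
F7 | step 3 | lithium 3,3-diethoxyprop-1-yn-1-ide | [Li+].[C-]#CC(OCC)OCC
F8 | step 10 | (2E)-1-[3-(diethoxymethyl)-6-methoxy-2,4-bis(methoxymethoxy)-5-methylphenyl]-3-(dimethylamino)-2-[(4-methoxyphenyl)methyl]prop-2-en-1-one | CN(C)/C=C(\Cc1ccc(OC)cc1)C(=O)c1c(OC)c(C)c(OCOC)c(C(OCC)OCC)c1OCOC
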